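**Remarks.** Atom labels: ring A is C1 (epoxide carbon bearing the chain), C2 (second epoxide carbon), C3 and C6 (carbinols), C4=C5 (CH2OH on C4). The chain is C1–Cc(OH)–Cb=Ca(CH3)–Cd=Ce–C1′. Ring B is C1′ (bonded to Ce), C2′ (gem-dimethyl), C3′ (CHOH) and C6′ (C(CH3)OH). Assumption: the ester-bearing centres of 2 may form as epimer mixtures; they are erased in steps 3 and 4, so only the (S,S) carbinol configuration matters. Compounds 1, 13 and 21 are taken as commercial.

Numbering used throughout (full names and SMILES follow the steps): 1 dimethyl succinylsuccinate; 2 diol diester; 3 bis-TBS diester; 4 bis-enolate; 5 bis-selenide; 6 bis-selenoxide; 7 twofold-symmetric diene diester; 8 peroxy enolate; 9 mono-epoxide diester; 10 epoxy diol; 11 mono-TBS epoxy alcohol; 12 epoxy aldehyde; 13 geranyl acetate; 14 (R)-epoxygeranyl acetate; 15 cyclised hydroxy acetate; 16 spiro-epoxide; 17 triol; 18 tetrazolyl sulfide; 19 sulfone diol; 20 bis-TES sulfone; 21 propargyl alcohol; 22 alkenylmagnesium intermediate; 23 (Z)-iodo allylic alcohol; 24 (Z)-iodoenal; 25 sulfonyl carbanion; 26 (1Z,3E)-dienyl iodide; 27 dienyllithium; 28 coupled carbinol (Cc epimers); 29 dienone; 30 penta-silyl ether with (S)-Cc–OH; 31 target.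

## Analysis of the target

The target (31) joins two carbocycles through a five-carbon dienyl carbinol chain. Ring A is a 7-oxabicyclo[4.1.0]hept-3-ene. C1 is a fully substituted epoxide carbon carrying the chain, C3 and C6 are secondary carbinols, and the C4=C5 alkene bears a hydroxymethyl group on C4. The two ring hydroxyls are cis to each other and trans to the epoxide oxygen. The chain has Cc of S configuration, a Z trisubstituted Ca=Cb bond and an E Cd=Ce bond. Ring B is a 2,2,6-trimethylcyclohexane in which the C3′ hydroxyl (R), the tertiary C6′ hydroxyl and the chain at C1′ are all equatorial and the C6′ methyl is axial, the pattern left by a chair epoxy-polyene cyclisation. The sensitive groups are the epoxide flanked by three hydroxyl-bearing carbons (epoxide migration in base, opening in acid), the dienylic Cc carbinol (ionisation) and the Z alkene (isomerisation); six hydroxyls must be freed at the end without disturbing them. The hard points are the quaternary epoxide carbon C1 within four contiguous ring stereocentres, the isolated Cc stereocentre, and the distance between rings A and B, which forces each to be made as a single enantiomer on its own. The strategy rests on the hidden twofold symmetry of ring A: C1 and C4 each carry one oxygenated carbon and C3 and C6 each carry a hydroxyl on the same face. Without the epoxide oxygen, ring A is therefore a twofold-symmetric cyclohexa-1,4-diene whose C1=C2 and C4=C5 alkenes are homotopic.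

## Retrosynthetic reasoning

**Protecting groups.** 31 is traced back to 30, in which every hydroxyl except Cc–OH is a silyl ether (TBS on ring A, TES on ring B). A single fluoride treatment then ends the synthesis, and no base-labile or hydrogenolysable group has to coexist with the epoxide and diene.

**Cc stereocentre and the Cb–Cc bond.** The Cb–Cc bond is cut because it divides the molecule into two halves of similar size, ring A as aldehyde 12 and the terpene as dienyl iodide 26. Cutting C1–Cc instead would require a carbanion at a fully substituted epoxide carbon. Addition of an alkenyl metal to an α-epoxy aldehyde is not trusted to give the S carbinol: the Felkin–Anh and chelate pictures both point to the other epimer. Cc is therefore set one stage later, by reducing ketone 29, which is made by oxidising the adduct mixture 28. In the ketone both pictures place the hydride on the face that gives S.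

**Cd=Ce bond.** 26 is cut at the E alkene into sulfone 20 and (Z)-iodoenal 24 (Julia–Kocienski olefination). The bulky, base-sensitive terpene then acts as the carbanion and the small aldehyde as the electrophile. The Z geometry of Ca=Cb is already locked in 24, which comes from 21 by a chelate-controlled anti carbometalation via 23.

**Ring B.** 20 comes from triol 17 by sulfur installation at the primary carbon and silylation. The tertiary carbinol of 17 is traced to spiro-epoxide 16 and so to the exocyclic alkene 15. The C1′–C2′ bond of 15 is cut to (R)-epoxide 14, made from 13 by asymmetric epoxidation of the remote alkene. The epoxide stereocentre becomes C3′ and, through a chair transition state, fixes C1′; the axial C2′ methyl later fixes C6′.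

**Ring A arms.** 12 is derived from mono-epoxide diester 9 through diol 10 and its mono-silyl ether 11. In 9 the two ester carbons are no longer equivalent: the one on the epoxide carbon becomes Cc, the one on the alkene becomes the C4 hydroxymethyl group.

**Key disconnection.** The C1–O and C2–O bonds of 9 are cut to give diene 7. Because the two enoates of 7 are related by a twofold axis, no site selectivity is needed, and the two cis silyl ethers leave only one open face. One reaction therefore sets C1 and C2 and tells the two arms apart.

**Precursor.** 7 is reached from saturated bis-silyloxy diester 3 by double selenenylation (5) and selenoxide elimination. 3 comes from diol 2, and 2 from commodity diester 1 by catalytic asymmetric hydrogenation of both ketones. All six ring carbons, both carboxyl carbons and both ring oxygens are present in 1; the hydrogenation supplies the only two stereocentres of 7.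

## Alternatives that were turned down

**Alternative 1: dihydropyranone template for the Z alkene.** The Cd–Ce bond is cut, with a temporary Ce–O acyl bond. Forward, the dianion of 3-methylbut-2-enoic acid A3 (two equivalents of a lithium amide) adds through its γ-carbon to terpene aldehyde A2 (identical with F11 below), and the adduct lactonises to dihydropyranone A1. Base-induced eliminative opening of A1 then gives the (2Z,4E)-dienoic acid A4.
- For: the six-membered ring enforces the Z geometry of Ca=Cb without any sensitive β-iodoenal, and the reagents are cheap. On the Z alkene this is stronger than the chosen route.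
- Against: the carboxyl carbon of A4 is Cc, so ring A would have to arrive as a C1 nucleophile and the epoxide be installed after coupling, next to a new carbinol, with face control still to be found. The strongly basic dianion meets an aldehyde that is hindered on both sides and carries a β-silyloxy group (enolisation, elimination, α- versus γ-attack). The acid oxidation level has to be adjusted afterwards.
- Comparison: it solves the diene but not ring A, and it gives up the symmetry that makes ring A short. The chosen route takes a longer path to the diene in exchange.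

**Alternative 2: cyclopentadiene mask.** Two temporary C–C bonds across C4=C5 are cut. Forward, a chiral oxazaborolidinium triflimide catalyses the endo Diels–Alder addition of cyclopentadiene A7 to quinone A6, giving adduct A5 with the angular silyloxymethyl group at C4. The convex face of the tricycle then directs nucleophilic epoxidation of C1=C2 and both carbonyl reductions, and a retro-Diels–Alder reaction returns C4=C5.
- For: every ring A stereocentre is relayed by a rigid framework, a well-precedented tactic for epoxycyclohexenols. Its stereocontrol is better documented than the key step chosen here.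
- Against: the dienophile alkene is trisubstituted and forms a quaternary carbon, so the cycloaddition is slow. The sequence (cycloaddition, epoxidation, reductions, protection, thermal cycloreversion) is longer than the five steps to 9, and the cycloreversion needs high temperature on an epoxide bis-silyl ether.
- Comparison: the chosen route offers fewer steps, no thermolysis and no site-selectivity problem, at the price of one less-precedented epoxidation.

**Alternative 3: propyne carbocupration linchpin.** Ca–Cd and Cb–Cc are cut in one operation. Forward, the alkenylcopper–magnesium reagent made from terpene vinyl iodide A8 (identical with F12 below) adds syn across propyne A9, and the resulting (Z)-dienylcopper adds to aldehyde 12, giving A10 (identical with 30).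
- For: it is the most convergent option; syn carbometalation guarantees the Z alkene, and the chain is built in fewer steps than the sulfone sequence. On step economy for the chain it is stronger.
- Against: it presupposes 12 and says nothing about ring A. Carbocupration of propyne by a hindered alkenylcopper is slow. The dienylcopper is a weak nucleophile toward a neopentylic epoxy aldehyde, and activating it endangers the epoxide. The Cc epimer expected from direct addition is the wrong one, so the oxidation–reduction pair would still be needed. Three valuable components are committed in one flask.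
- Comparison: the chosen route separates these risks and supplies 12. The carbometalation logic is kept as the fallback for step 18.

Key step: step 5

## Route

Step 1
Reactants: 1 dimethyl succinylsuccinate (dimethyl 2,5-dioxocyclohexane-1,4-dicarboxylate)
Product: 2 dimethyl (1S,2S,4S,5S)-2,5-dihydroxycyclohexane-1,4-dicarboxylate
Conditions: H2 (100 atm), RuCl2[(S)-BINAP] (1 mol %), CH2Cl2/MeOH, 50 °C
Reagents that add atoms: none
Why: Noyori asymmetric hydrogenation of cyclic β-keto esters with dynamic kinetic resolution; the (S)-ligand should give the (S)-carbinol at each ketone, and because the two keto-ester halves are related by a twofold axis, equal configuration at both carbinols means the cis diol. The ester-bearing centres (trans by reduction of the faster-reacting epimer) are erased later, and the second reduction should raise the optical purity of the twofold-symmetric diol at the cost of a little meso isomer.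

Step 2
Reactants: 2 dimethyl (1S,2S,4S,5S)-2,5-dihydroxycyclohexane-1,4-dicarboxylate
Product: 3 dimethyl (1S,2S,4S,5S)-2,5-bis(tert-butyldimethylsilyloxy)cyclohexane-1,4-dicarboxylate
Conditions: TBSOTf (2.4 equiv), 2,6-lutidine, CH2Cl2, 0 °C
Reagents that add atoms: tert-butyldimethylsilyl trifluoromethanesulfonate, CC(C)(C)[Si](C)(C)OS(=O)(=O)C(F)(F)F
Why: Silyl ether formation with a silyl triflate under non-nucleophilic base, which avoids retro-aldol or elimination of the β-hydroxy esters; the bulky ethers are the face-directing groups of step 5.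

Step 3
Reactants: 3 dimethyl (1S,2S,4S,5S)-2,5-bis(tert-butyldimethylsilyloxy)cyclohexane-1,4-dicarboxylate
Product: 5 dimethyl (1S,2S,4S,5S)-2,5-bis(tert-butyldimethylsilyloxy)-1,4-bis(phenylselanyl)cyclohexane-1,4-dicarboxylate, via bis(lithium enolate) 4 (not isolated)
Conditions: LiN(iPr)2 (2.5 equiv), THF, −78 °C, short enolisation time; PhSeBr (2.6 equiv), −78 °C
Reagents that add atoms: phenylselanyl bromide, Br[Se]c1ccccc1
Why: Kinetic ester enolate formation and α-selenenylation; at −78 °C the lithium enolate should be trapped faster than it expels the poor silanolate leaving group, and PhSeBr should enter anti to the neighbouring silyl ether. The configuration of the new selenium-bearing centres is of no consequence because both become sp2 in step 4.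

Step 4
Reactants: 5 dimethyl (1S,2S,4S,5S)-2,5-bis(tert-butyldimethylsilyloxy)-1,4-bis(phenylselanyl)cyclohexane-1,4-dicarboxylate
Product: 7 dimethyl (3S,6S)-3,6-bis(tert-butyldimethylsilyloxy)cyclohexa-1,4-diene-1,4-dicarboxylate, via bis(selenoxide) 6 (not isolated)
Conditions: 30 % H2O2, pyridine, CH2Cl2, 0 °C → rt
Reagents that add atoms: none
Why: Selenoxide syn elimination; each selenoxide should eliminate toward the ring CH2 and not toward the silyloxy carbon, following the general preference of selenoxides for allylic ethers over enol ethers. Pyridine buffers the selenium acids so that the base- and acid-sensitive diene survives.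

Step 5
Reactants: 7 dimethyl (3S,6S)-3,6-bis(tert-butyldimethylsilyloxy)cyclohexa-1,4-diene-1,4-dicarboxylate
Product: 9 dimethyl (1S,2S,5R,6S)-2,5-bis(tert-butyldimethylsilyloxy)-7-oxabicyclo[4.1.0]hept-3-ene-1,4-dicarboxylate, via lithium β-peroxy enolate 8 (not isolated)
Conditions: tBuOOH (anhydrous, 1.5 equiv), nBuLi (1.0 equiv), THF, −78 °C; then 7 (1.0 equiv), −78 → −20 °C, stopped at partial conversion; pH 7 buffer
Reagents that add atoms: tert-butyl hydroperoxide (used as its lithium salt), CC(C)(C)OO
Why: This is a Weitz–Scheffer-type nucleophilic epoxidation of an enoate with lithium tert-butyl peroxide, the closest known reaction being the same epoxidation of simple α,β-unsaturated esters. The peroxide anion adds in conjugate fashion to C2 of one enoate, giving ester enolate 8. The enolate carbon C1 then attacks the proximal peroxide oxygen and expels tert-butoxide, closing the oxirane by a 3-exo-tet displacement at oxygen. The C2 stereocentre is set by the face of the conjugate addition, which should be the face opposite the silyl ether on the adjacent C3 and the one on C6, both of which lie on the same side of the nearly flat ring. C1 follows from C2 because the closure is suprafacial, so the epoxide ends trans to both silyl ethers. No site selectivity is needed: the twofold axis makes attack at C2 and at C5 lead to the same compound, and the reaction itself differentiates the two ester arms. The step does need mono-selectivity, handled by one equivalent of peroxide, low temperature and recycling of recovered 7. It also needs suppression of γ-deprotonation followed by loss of silanol (aromatisation), for which the excess hydroperoxide keeps the liberated tert-butoxide protonated and the medium no more basic than the peroxide anion. The allylic silyloxy groups on C3 and C6 also raise the electrophilicity of the trisubstituted enoate.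

Step 6
Reactants: 9 dimethyl (1S,2S,5R,6S)-2,5-bis(tert-butyldimethylsilyloxy)-7-oxabicyclo[4.1.0]hept-3-ene-1,4-dicarboxylate
Product: 10 [(1S,2S,5R,6S)-2,5-bis(tert-butyldimethylsilyloxy)-7-oxabicyclo[4.1.0]hept-3-ene-1,4-diyl]dimethanol
Conditions: iBu2AlH (5 equiv), CH2Cl2, −78 → −40 °C; aqueous potassium sodium tartrate
Reagents that add atoms: none
Why: Aluminium hydride reduction of a glycidic ester and an enoate to the primary alcohols; at low temperature iBu2AlH reduces esters 1,2 and should leave the epoxide and the alkene untouched.

Step 7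
Reactants: 10 [(1S,2S,5R,6S)-2,5-bis(tert-butyldimethylsilyloxy)-7-oxabicyclo[4.1.0]hept-3-ene-1,4-diyl]dimethanol
Product: 11 [(1S,2S,5R,6S)-2,5-bis(tert-butyldimethylsilyloxy)-4-(tert-butyldimethylsilyloxymethyl)-7-oxabicyclo[4.1.0]hept-3-en-1-yl]methanol
Conditions: TBSCl (1.05 equiv), imidazole, CH2Cl2, −30 → 0 °C
Reagents that add atoms: tert-butyldimethylsilyl chloride, CC(C)(C)[Si](C)(C)Cl
Why: Sterically controlled mono-silylation; the allylic CH2OH on sp2 C4 is less hindered than the neopentylic CH2OH on the quaternary epoxide carbon, which also sits next to the cis silyl ether on C6, so the chlorosilane should react first at C4.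

Step 8
Reactants: 11 [(1S,2S,5R,6S)-2,5-bis(tert-butyldimethylsilyloxy)-4-(tert-butyldimethylsilyloxymethyl)-7-oxabicyclo[4.1.0]hept-3-en-1-yl]methanol
Product: 12 (1S,2S,5R,6S)-2,5-bis(tert-butyldimethylsilyloxy)-4-(tert-butyldimethylsilyloxymethyl)-7-oxabicyclo[4.1.0]hept-3-ene-1-carbaldehyde
Conditions: Dess–Martin periodinane, NaHCO3, CH2Cl2, 0 °C → rt
Reagents that add atoms: none
Why: Dess–Martin oxidation under buffered, non-basic conditions; the aldehyde has no α-hydrogen, so neither epimerisation nor enolisation can occur.

Step 9
Reactants: 13 geranyl acetate [(2E)-3,7-dimethylocta-2,6-dien-1-yl acetate]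
Product: 14 (2E)-5-[(2R)-3,3-dimethyloxiran-2-yl]-3-methylpent-2-en-1-yl acetate
Conditions: D-fructose-derived Shi ketone (0.3 equiv), KHSO5 (as 2KHSO5·KHSO4·K2SO4), K2CO3, Bu4NHSO4, Na2B4O7 buffer, MeCN/CH2(OMe)2/H2O, 0 °C
Reagents that add atoms: potassium peroxymonosulfate, [K+].[O-]S(=O)(=O)OO
Why: Shi asymmetric epoxidation; the chiral dioxirane should attack the electron-rich 6,7-alkene and not the alkene deactivated by the allylic acetate, and the D-fructose-derived ketone gives the R epoxide from trisubstituted alkenes of this type through the spiro transition state.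

Step 10
Reactants: 14 (2E)-5-[(2R)-3,3-dimethyloxiran-2-yl]-3-methylpent-2-en-1-yl acetate
Product: 15 [(1S,3R)-3-hydroxy-2,2-dimethyl-6-methylidenecyclohexyl]methyl acetate
Conditions: Cp2TiCl2 (2.2 equiv), Mn dust, THF, rt (Cp2TiCl, trivalent titanium, formed first); slow addition of 14; 1 M HCl work-up
Reagents that add atoms: none
Why: Titanocene-mediated radical epoxy-polyene cyclisation; homolytic opening of the epoxide gives the tertiary radical, which closes the six-membered ring through a chair in which the titanium alkoxide and the acetoxymethyl group are equatorial, so C3′ (from the epoxide) fixes C1′. The cyclised tertiary radical is trapped by a second trivalent titanium and should lose β-hydride to the exocyclic alkene.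

Step 11
Reactants: 15 [(1S,3R)-3-hydroxy-2,2-dimethyl-6-methylidenecyclohexyl]methyl acetate
Product: 16 [(3R,4S,6R)-6-hydroxy-5,5-dimethyl-1-oxaspiro[2.5]octan-4-yl]methyl acetate
Conditions: mCPBA, NaHCO3, CH2Cl2, 0 °C
Reagents that add atoms: 3-chloroperoxybenzoic acid, OOC(=O)c1cccc(Cl)c1
Why: Prilezhaev epoxidation under steric control; with both ring substituents equatorial the chair is fixed, the axial C2′ methyl lies 1,3-diaxial to the axial approach at C6′, and the peracid should therefore deliver oxygen from the equatorial side, as in the related decalin series with an angular methyl.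

Step 12
Reactants: 16 [(3R,4S,6R)-6-hydroxy-5,5-dimethyl-1-oxaspiro[2.5]octan-4-yl]methyl acetate
Product: 17 (1R,2S,4R)-2-(hydroxymethyl)-1,3,3-trimethylcyclohexane-1,4-diol
Conditions: LiAlH4, THF, 0 °C → 40 °C; aqueous NaOH work-up
Reagents that add atoms: none
Why: Hydride opening of a 2,2-disubstituted oxirane at its CH2 carbon, leaving the equatorial tertiary alcohol and an axial methyl at C6′ without touching the stereocentre; the same reagent reduces the acetate to the primary alcohol.

Step 13
Reactants: 17 (1R,2S,4R)-2-(hydroxymethyl)-1,3,3-trimethylcyclohexane-1,4-diol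
Product: 18 (1R,2R,4R)-1,3,3-trimethyl-2-{[(1-phenyl-1H-tetrazol-5-yl)sulfanyl]methyl}cyclohexane-1,4-diol
Conditions: 1-phenyl-1H-tetrazole-5-thiol, PPh3, diisopropyl azodicarboxylate, THF, 0 °C → rt
Reagents that add atoms: 1-phenyl-1H-tetrazole-5-thiol, Sc1nnnn1-c1ccccc1
Why: Mitsunobu thioetherification; only the primary hydroxyl should be activated, because the secondary one is flanked by the gem-dimethyl carbon and the tertiary one cannot react, and the acidic thiol outcompetes intramolecular ether formation.

Step 14
Reactants: 18 (1R,2R,4R)-1,3,3-trimethyl-2-{[(1-phenyl-1H-tetrazol-5-yl)sulfanyl]methyl}cyclohexane-1,4-diol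
Product: 19 (1R,2R,4R)-1,3,3-trimethyl-2-{[(1-phenyl-1H-tetrazol-5-yl)sulfonyl]methyl}cyclohexane-1,4-diol
Conditions: (NH4)6Mo7O24·4H2O (10 mol %), 30 % H2O2, EtOH, 0 °C → rt
Reagents that add atoms: hydrogen peroxide, OO
Why: Molybdate-catalysed oxidation of a sulfide to the sulfone; it is done before silylation so that no acid-labile silyl ether is exposed to the peroxide medium.

Step 15
Reactants: 19 (1R,2R,4R)-1,3,3-trimethyl-2-{[(1-phenyl-1H-tetrazol-5-yl)sulfonyl]methyl}cyclohexane-1,4-diol
Product: 20 1-phenyl-5-({[(1R,3R,6R)-2,2,6-trimethyl-3,6-bis(triethylsilyloxy)cyclohexyl]methyl}sulfonyl)-1H-tetrazole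
Conditions: TESOTf (3 equiv), 2,6-lutidine, CH2Cl2, −78 → 0 °C
Reagents that add atoms: triethylsilyl trifluoromethanesulfonate, CC[Si](CC)(CC)OS(=O)(=O)C(F)(F)F
Why: Silyl triflate silylation, reactive enough for the tertiary hydroxyl; the tertiary silyl ether also removes the alkoxide that could otherwise interfere with the sulfonyl carbanion in step 18.

Step 16
Reactants: 21 prop-2-yn-1-ol
Product: 23 (2Z)-3-iodo-2-methylprop-2-en-1-ol, via alkenylmagnesium alkoxide 22 (not isolated)
Conditions: MeMgBr (3 equiv), CuI (10 mol %), Et2O/THF, −10 °C → rt; then I2, −10 °C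
Reagents that add atoms: methylmagnesium bromide, C[Mg]Br; iodine, II
Why: Copper-catalysed anti carbomagnesiation of a propargylic alkoxide; methyl adds to the internal carbon and magnesium ends on the terminal carbon in a five-membered chelate with the alkoxide, so iodinolysis with retention gives iodine cis to the CH2OH group, which is the Z geometry required for Ca=Cb.

Step 17
Reactants: 23 (2Z)-3-iodo-2-methylprop-2-en-1-ol
Product: 24 (2Z)-3-iodo-2-methylprop-2-enal
Conditions: activated MnO2, CH2Cl2, rt, dark; filtered solution used at once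
Reagents that add atoms: none
Why: Heterogeneous allylic oxidation with MnO2 under neutral conditions, chosen because the β-iodoenal can isomerise by addition–elimination if acid, base or nucleophiles are present.

Step 18
Reactants: 20 1-phenyl-5-({[(1R,3R,6R)-2,2,6-trimethyl-3,6-bis(triethylsilyloxy)cyclohexyl]methyl}sulfonyl)-1H-tetrazole; 24 (2Z)-3-iodo-2-methylprop-2-enal
Product: 26 (1Z,3E)-1-iodo-2-methyl-4-[(1R,3R,6R)-2,2,6-trimethyl-3,6-bis(triethylsilyloxy)cyclohexyl]buta-1,3-diene, via potassium sulfonyl carbanion 25 (not isolated)
Conditions: KN(SiMe3)2 (1.1 equiv), 1,2-dimethoxyethane, −60 °C; then 24, −60 °C → rt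
Reagents that add atoms: none
Why: Julia–Kocienski olefination; addition of the bulky α-sulfonyl carbanion to the aldehyde, Smiles rearrangement and loss of SO2 and the tetrazololate should give the E Cd=Ce alkene, the large ring B substituent favouring the anti adduct. The Ca=Cb geometry is carried over from 24, since no anion is delocalised across it.

Step 19
Reactants: 26 (1Z,3E)-1-iodo-2-methyl-4-[(1R,3R,6R)-2,2,6-trimethyl-3,6-bis(triethylsilyloxy)cyclohexyl]buta-1,3-diene; 12 (1S,2S,5R,6S)-2,5-bis(tert-butyldimethylsilyloxy)-4-(tert-butyldimethylsilyloxymethyl)-7-oxabicyclo[4.1.0]hept-3-ene-1-carbaldehyde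
Product: 28 penta-silylated derivative of the target with free Cc hydroxyl as a mixture of Cc epimers, via dienyllithium 27 (not isolated)
Conditions: 26 (1.3 equiv), tBuLi (2.6 equiv), Et2O, −78 °C; then 12, −78 °C; H2O quench
Reagents that add atoms: none
Why: Iodine–lithium exchange with retention of alkene geometry and 1,2-addition of the alkenyllithium to a non-enolisable aldehyde, which at −78 °C is far more electrophilic than the epoxide. Felkin–Anh and chelate arrangements both point to the R carbinol as the major epimer, so the mixture is not separated and Cc is set in step 21.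

Step 20
Reactants: 28 penta-silylated derivative of the target with free Cc hydroxyl as a mixture of Cc epimers
Product: 29 the corresponding Cc ketone (epoxy dienone)
Conditions: Dess–Martin periodinane, NaHCO3, CH2Cl2, 0 °C
Reagents that add atoms: none
Why: Dess–Martin oxidation of a hindered allylic alcohol under buffered conditions; both epimers converge on one ketone, and the mild, short reaction should limit electrocyclisation or isomerisation of the Z dienone.

Step 21
Reactants: 29 the corresponding Cc ketone (epoxy dienone)
Product: 30 penta-silylated derivative of the target with free (S)-Cc hydroxyl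
Conditions: Zn(BH4)2, Et2O, −30 → 0 °C
Reagents that add atoms: none
Why: Chelation-controlled reduction of an α,β-epoxy ketone; zinc bridges the carbonyl and epoxide oxygens and hydride enters Cc from the side remote from C2, which gives the S carbinol. The Felkin–Anh arrangement with the C1–O bond anti to the hydride predicts the same epimer, and 1,2-reduction of conjugated ketones is the normal course with this reagent.

Step 22
Reactants: 30 penta-silylated derivative of the target with free (S)-Cc hydroxyl
Product: 31 target
Conditions: HF·pyridine, excess pyridine, THF, 0 °C → rt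
Reagents that add atoms: none
Why: Fluoride-mediated cleavage of all five silyl ethers in a pyridine-buffered medium, which avoids both the alkoxide-driven epoxide migration of a basic fluoride source and the acid ionisation of the dienylic carbinol; no stereocentre is touched.

## Compound list

1 | dimethyl succinylsuccinate (dimethyl 2,5-dioxocyclohexane-1,4-dicarboxylate) | COC(=O)C1CC(=O)C(C(=O)OC)CC1=O | starting material
2 | dimethyl (1S,2S,4S,5S)-2,5-dihydroxycyclohexane-1,4-dicarboxylate | COC(=O)[C@H]1C[C@H](O)[C@@H](C(=O)OC)C[C@@H]1O | intermediate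
3 | dimethyl (1S,2S,4S,5S)-2,5-bis(tert-butyldimethylsilyloxy)cyclohexane-1,4-dicarboxylate | COC(=O)[C@H]1C[C@H](O[Si](C)(C)C(C)(C)C)[C@@H](C(=O)OC)C[C@@H]1O[Si](C)(C)C(C)(C)C | intermediate
4 | bis(lithium enolate) of 3 | COC(O[Li])=C1C[C@H](O[Si](C)(C)C(C)(C)C)C(=C(OC)O[Li])C[C@@H]1O[Si](C)(C)C(C)(C)C | intermediate (not isolated)
5 | dimethyl (1S,2S,4S,5S)-2,5-bis(tert-butyldimethylsilyloxy)-1,4-bis(phenylselanyl)cyclohexane-1,4-dicarboxylate (each PhSe trans to the neighbouring silyl ether) | COC(=O)[C@]1([Se]c2ccccc2)C[C@H](O[Si](C)(C)C(C)(C)C)[C@@](C(=O)OC)([Se]c2ccccc2)C[C@@H]1O[Si](C)(C)C(C)(C)C | intermediate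
6 | bis(selenoxide) of 5 | COC(=O)[C@]1([Se](=O)c2ccccc2)C[C@H](O[Si](C)(C)C(C)(C)C)[C@@](C(=O)OC)([Se](=O)c2ccccc2)C[C@@H]1O[Si](C)(C)C(C)(C)C | intermediate (not isolated)
7 | dimethyl (3S,6S)-3,6-bis(tert-butyldimethylsilyloxy)cyclohexa-1,4-diene-1,4-dicarboxylate | COC(=O)C1=C[C@H](O[Si](C)(C)C(C)(C)C)C(C(=O)OC)=C[C@@H]1O[Si](C)(C)C(C)(C)C | intermediate
8 | lithium ester enolate carrying the tert-butylperoxy group on C2, trans to both silyl ethers | COC(O[Li])=C1[C@@H](OOC(C)(C)C)[C@H](O[Si](C)(C)C(C)(C)C)C(C(=O)OC)=C[C@@H]1O[Si](C)(C)C(C)(C)C | intermediate (not isolated)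
9 | dimethyl (1S,2S,5R,6S)-2,5-bis(tert-butyldimethylsilyloxy)-7-oxabicyclo[4.1.0]hept-3-ene-1,4-dicarboxylate | COC(=O)[C@]12O[C@H]1[C@H](O[Si](C)(C)C(C)(C)C)C(C(=O)OC)=C[C@@H]2O[Si](C)(C)C(C)(C)C | intermediate
10 | [(1S,2S,5R,6S)-2,5-bis(tert-butyldimethylsilyloxy)-7-oxabicyclo[4.1.0]hept-3-ene-1,4-diyl]dimethanol | OC[C@]12O[C@H]1[C@H](O[Si](C)(C)C(C)(C)C)C(CO)=C[C@@H]2O[Si](C)(C)C(C)(C)C | intermediate
11 | [(1S,2S,5R,6S)-2,5-bis(tert-butyldimethylsilyloxy)-4-(tert-butyldimethylsilyloxymethyl)-7-oxabicyclo[4.1.0]hept-3-en-1-yl]methanol | OC[C@]12O[C@H]1[C@H](O[Si](C)(C)C(C)(C)C)C(CO[Si](C)(C)C(C)(C)C)=C[C@@H]2O[Si](C)(C)C(C)(C)C | intermediate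
12 | (1S,2S,5R,6S)-2,5-bis(tert-butyldimethylsilyloxy)-4-(tert-butyldimethylsilyloxymethyl)-7-oxabicyclo[4.1.0]hept-3-ene-1-carbaldehyde | O=C[C@]12O[C@H]1[C@H](O[Si](C)(C)C(C)(C)C)C(CO[Si](C)(C)C(C)(C)C)=C[C@@H]2O[Si](C)(C)C(C)(C)C | intermediate
13 | geranyl acetate | CC(C)=CCC/C(C)=C/COC(C)=O | starting material
14 | (2E)-5-[(2R)-3,3-dimethyloxiran-2-yl]-3-methylpent-2-en-1-yl acetate | CC(=O)OC/C=C(C)/CC[C@H]1OC1(C)C | intermediate
15 | [(1S,3R)-3-hydroxy-2,2-dimethyl-6-methylidenecyclohexyl]methyl acetate | CC(=O)OC[C@@H]1C(C)(C)[C@H](O)CCC1=C | intermediate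
16 | [(3R,4S,6R)-6-hydroxy-5,5-dimethyl-1-oxaspiro[2.5]octan-4-yl]methyl acetate | CC(=O)OC[C@@H]1C(C)(C)[C@H](O)CC[C@@]1(C2)O2 | intermediate
17 | (1R,2S,4R)-2-(hydroxymethyl)-1,3,3-trimethylcyclohexane-1,4-diol | OC[C@@H]1C(C)(C)[C@H](O)CC[C@@]1(C)O | intermediate
18 | (1R,2R,4R)-1,3,3-trimethyl-2-{[(1-phenyl-1H-tetrazol-5-yl)sulfanyl]methyl}cyclohexane-1,4-diol | c1ccccc1-n1nnnc1SC[C@@H]1C(C)(C)[C@H](O)CC[C@@]1(C)O | intermediate
19 | (1R,2R,4R)-1,3,3-trimethyl-2-{[(1-phenyl-1H-tetrazol-5-yl)sulfonyl]methyl}cyclohexane-1,4-diol | O=S(=O)(C[C@@H]1C(C)(C)[C@H](O)CC[C@@]1(C)O)c1nnnn1-c1ccccc1 | intermediate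
20 | 1-phenyl-5-({[(1R,3R,6R)-2,2,6-trimethyl-3,6-bis(triethylsilyloxy)cyclohexyl]methyl}sulfonyl)-1H-tetrazole | O=S(=O)(C[C@@H]1C(C)(C)[C@H](O[Si](CC)(CC)CC)CC[C@@]1(C)O[Si](CC)(CC)CC)c1nnnn1-c1ccccc1 | intermediate
21 | prop-2-yn-1-ol | C#CCO | starting material
22 | (Z)-alkenylmagnesium bromide with magnesium cis to the CH2O–MgBr group | Br[Mg]/C=C(/C)CO[Mg]Br | intermediate (not isolated)
23 | (2Z)-3-iodo-2-methylprop-2-en-1-ol | OC/C(C)=C\I | intermediate
24 | (2Z)-3-iodo-2-methylprop-2-enal | O=C/C(C)=C\I | intermediate
25 | potassium salt of the α-sulfonyl carbanion of 20 | [K+].O=S(=O)([CH-][C@@H]1C(C)(C)[C@H](O[Si](CC)(CC)CC)CC[C@@]1(C)O[Si](CC)(CC)CC)c1nnnn1-c1ccccc1 | intermediate (not isolated)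
26 | (1Z,3E)-1-iodo-2-methyl-4-[(1R,3R,6R)-2,2,6-trimethyl-3,6-bis(triethylsilyloxy)cyclohexyl]buta-1,3-diene | CC(=C/I)/C=C/[C@@H]1C(C)(C)[C@H](O[Si](CC)(CC)CC)CC[C@@]1(C)O[Si](CC)(CC)CC | intermediate
27 | (1Z,3E)-dienyllithium from 26 | CC(=C/[Li])/C=C/[C@@H]1C(C)(C)[C@H](O[Si](CC)(CC)CC)CC[C@@]1(C)O[Si](CC)(CC)CC | intermediate (not isolated)
28 | penta-silylated derivative of the target with free Cc hydroxyl, both Cc epimers (ring A as in 12, ring B and diene as in 26) | CC(=C/C(O)[C@]12O[C@H]1[C@H](O[Si](C)(C)C(C)(C)C)C(CO[Si](C)(C)C(C)(C)C)=C[C@@H]2O[Si](C)(C)C(C)(C)C)/C=C/[C@@H]1C(C)(C)[C@H](O[Si](CC)(CC)CC)CC[C@@]1(C)O[Si](CC)(CC)CC | intermediate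
29 | Cc ketone of 28 (2Z,4E epoxy dienone) | CC(=C/C(=O)[C@]12O[C@H]1[C@H](O[Si](C)(C)C(C)(C)C)C(CO[Si](C)(C)C(C)(C)C)=C[C@@H]2O[Si](C)(C)C(C)(C)C)/C=C/[C@@H]1C(C)(C)[C@H](O[Si](CC)(CC)CC)CC[C@@]1(C)O[Si](CC)(CC)CC | intermediate
30 | penta-silylated derivative of the target with free (S)-Cc hydroxyl | CC(=C/[C@H](O)[C@]12O[C@H]1[C@H](O[Si](C)(C)C(C)(C)C)C(CO[Si](C)(C)C(C)(C)C)=C[C@@H]2O[Si](C)(C)C(C)(C)C)/C=C/[C@@H]1C(C)(C)[C@H](O[Si](CC)(CC)CC)CC[C@@]1(C)O[Si](CC)(CC)CC | intermediate
31 | target | CC(=C/[C@H](O)[C@]12O[C@H]1[C@H](O)C(CO)=C[C@@H]2O)/C=C/[C@@H]1C(C)(C)[C@H](O)CC[C@@]1(C)O | target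

## Step count and least certain steps

Total: 22 steps. Longest linear sequence: 12 steps (1 → 12 in eight steps, or 13 → 26 in eight steps, followed by steps 19–22).

**Step 5 (key step).** Most likely failures are over-oxidation to the bis-epoxide, because the product still holds a reactive enoate, and aromatisation by γ-deprotonation and loss of silanol if free alkoxide builds up. The conjugate addition to a trisubstituted enoate may also be slow.
Fallback: starting from 7, both esters are reduced with iBu2AlH to the twofold-symmetric bis(allylic alcohol), [(3S,6S)-3,6-bis(tert-butyldimethylsilyloxy)cyclohexa-1,4-diene-1,4-diyl]dimethanol F1. One of its two homotopic allylic alcohol units is then epoxidised under hydroxyl direction (VO(acac)2 with tBuOOH, or Ti(OiPr)4 with a dialkyl tartrate matched to the face left open by the silyl ethers). This neutral, electrophilic oxidation gives 10 directly, where the route is rejoined; the symmetry argument is unchanged.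

**Step 3.** The enolate may expel silanolate (β-elimination) before it is selenenylated, or the second enolisation may be incomplete.
Fallback: starting from 2, the hydroxyls are kept as lithium alkoxides, which are not leaving groups (Fráter–Seebach-type alkoxide enolate, excess LiN(iPr)2, then PhSeBr). This gives dimethyl 2,5-dihydroxy-1,4-bis(phenylselanyl)cyclohexane-1,4-dicarboxylate F2. Oxidative elimination gives dimethyl (3S,6S)-3,6-dihydroxycyclohexa-1,4-diene-1,4-dicarboxylate F3, and silylation with TBSOTf returns to 7.

**Step 1.** The strongly enolised, poorly soluble substrate may be reduced incompletely, and weaker control at the second carbonyl would raise the meso diol content.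
Fallback: starting from 1, a biocatalytic reduction (baker's yeast or an (S)-selective ketoreductase with cofactor recycling), known to give (S)-carbinols cis to the ester with 2-oxocycloalkanecarboxylates, would give dimethyl (1R,2S,4R,5S)-2,5-dihydroxycyclohexane-1,4-dicarboxylate F4. Silylation gives its bis-TBS ether F5, and deprotonation of F5 gives the same enolate 4, so the route is rejoined at 5.

**Step 7.** The two primary alcohols may not be told apart well enough, giving bis-silylation or the wrong mono-ether.
Fallback: starting from 10, MnO2 oxidises only the allylic alcohol to the hydroxy enal F6. The remaining neopentylic hydroxyl is capped as the triethylsilyl ether F7 and the aldehyde is reduced (NaBH4, CeCl3) to the allylic alcohol F8, which is silylated with TBSCl to F9. Mild acid methanolysis removes the primary triethylsilyl group and returns to 11.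

**Step 18.** E selectivity at Cd=Ce may erode with a conjugated aldehyde, and the β-iodoenal may isomerise by addition–elimination before it is consumed.
Fallback: starting from 17, exhaustive silylation gives the tris-TES ether F10. Swern conditions convert its primary silyl ether directly into aldehyde F11, and Takai olefination (CrCl2, CHI3) gives the (E)-vinyl iodide F12. Iodine–lithium exchange, transmetalation to an alkenylcopper (MgBr2, CuBr·SMe2), syn carbocupration of propyne and iodinolysis then give 26, with both alkene geometries set by mechanism.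

**Step 21.** Hydride delivery may show poor or reversed facial selectivity if the chelate does not form next to the bulky C6 silyl ether, and some conjugate reduction is possible.
Fallback: starting from 29 and returning to 30, the reduction is put under reagent control with an oxazaborolidine-catalysed borane reduction (Corey–Bakshi–Shibata), using the catalyst enantiomer that gives the S carbinol. Any wrong epimer is returned to 29 by step 20. No new compound is involved.

## Further compounds

F1 | step 5 | [(3S,6S)-3,6-bis(tert-butyldimethylsilyloxy)cyclohexa-1,4-diene-1,4-diyl]dimethanol | OCC1=C[C@H](O[Si](C)(C)C(C)(C)C)C(CO)=C[C@@H]1O[Si](C)(C)C(C)(C)C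
F2 | step 3 | dimethyl (1S,2S,4S,5S)-2,5-dihydroxy-1,4-bis(phenylselanyl)cyclohexane-1,4-dicarboxylate | COC(=O)[C@]1([Se]c2ccccc2)C[C@H](O)[C@@](C(=O)OC)([Se]c2ccccc2)C[C@@H]1O
F3 | step 3 | dimethyl (3S,6S)-3,6-dihydroxycyclohexa-1,4-diene-1,4-dicarboxylate | COC(=O)C1=C[C@H](O)C(C(=O)OC)=C[C@@H]1O
F4 | step 1 | dimethyl (1R,2S,4R,5S)-2,5-dihydroxycyclohexane-1,4-dicarboxylate | COC(=O)[C@@H]1C[C@H](O)[C@H](C(=O)OC)C[C@@H]1O
F5 | step 1 | dimethyl (1R,2S,4R,5S)-2,5-bis(tert-butyldimethylsilyloxy)cyclohexane-1,4-dicarboxylate | COC(=O)[C@@H]1C[C@H](O[Si](C)(C)C(C)(C)C)[C@H](C(=O)OC)C[C@@H]1O[Si](C)(C)C(C)(C)C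
F6 | step 7 | ring A epoxide with free CH2OH on C1 and formyl group on C4 (configuration as in 10) | OC[C@]12O[C@H]1[C@H](O[Si](C)(C)C(C)(C)C)C(C=O)=C[C@@H]2O[Si](C)(C)C(C)(C)C
F7 | step 7 | triethylsilyl ether of F6 | CC[Si](CC)(CC)OC[C@]12O[C@H]1[C@H](O[Si](C)(C)C(C)(C)C)C(C=O)=C[C@@H]2O[Si](C)(C)C(C)(C)C
F8 | step 7 | allylic alcohol from reduction of F7 | CC[Si](CC)(CC)OC[C@]12O[C@H]1[C@H](O[Si](C)(C)C(C)(C)C)C(CO)=C[C@@H]2O[Si](C)(C)C(C)(C)C
F9 | step 7 | tert-butyldimethylsilyl ether of F8 | CC[Si](CC)(CC)OC[C@]12O[C@H]1[C@H](O[Si](C)(C)C(C)(C)C)C(CO[Si](C)(C)C(C)(C)C)=C[C@@H]2O[Si](C)(C)C(C)(C)C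
F10 | step 18 | tris(triethylsilyl) ether of 17 | CC[Si](CC)(CC)OC[C@@H]1C(C)(C)[C@H](O[Si](CC)(CC)CC)CC[C@@]1(C)O[Si](CC)(CC)CC
F11 | step 18 | (1R,3R,6R)-2,2,6-trimethyl-3,6-bis(triethylsilyloxy)cyclohexane-1-carbaldehyde | O=C[C@@H]1C(C)(C)[C@H](O[Si](CC)(CC)CC)CC[C@@]1(C)O[Si](CC)(CC)CC
F12 | step 18 | (E)-2-iodoethenyl derivative of ring B, bis-TES ether | I/C=C/[C@@H]1C(C)(C)[C@H](O[Si](CC)(CC)CC)CC[C@@]1(C)O[Si](CC)(CC)CC
F0 | step 21 | none | none
A1 | alternative 1 | 4-methyl-6-[2,2,6-trimethyl-3,6-bis(triethylsilyloxy)cyclohexyl]-5,6-dihydro-2H-pyran-2-one (one Ce epimer) | CC1=CC(=O)O[C@H](C1)[C@@H]2C(C)(C)[C@H](O[Si](CC)(CC)CC)CC[C@@]2(C)O[Si](CC)(CC)CC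
A2 | alternative 1 | (1R,3R,6R)-2,2,6-trimethyl-3,6-bis(triethylsilyloxy)cyclohexane-1-carbaldehyde | O=C[C@@H]1C(C)(C)[C@H](O[Si](CC)(CC)CC)CC[C@@]1(C)O[Si](CC)(CC)CC
A3 | alternative 1 | 3-methylbut-2-enoic acid | CC(C)=CC(=O)O
A4 | alternative 1 | (2Z,4E)-3-methyl-5-[2,2,6-trimethyl-3,6-bis(triethylsilyloxy)cyclohexyl]penta-2,4-dienoic acid | CC(=C/C(=O)O)/C=C/[C@@H]1C(C)(C)[C@H](O[Si](CC)(CC)CC)CC[C@@]1(C)O[Si](CC)(CC)CC
A5 | alternative 2 | endo cyclopentadiene–quinone adduct with angular silyloxymethyl group at C4 | O=C1C=C(CO[Si](C)(C)C(C)(C)C)C(=O)[C@H]2[C@H]3C=C[C@H](C3)[C@@]12CO[Si](C)(C)C(C)(C)C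
A6 | alternative 2 | 2,5-bis(tert-butyldimethylsilyloxymethyl)cyclohexa-2,5-diene-1,4-dione | O=C1C=C(CO[Si](C)(C)C(C)(C)C)C(=O)C=C1CO[Si](C)(C)C(C)(C)C
A7 | alternative 2 | cyclopenta-1,3-diene | C1=CC=CC1
A8 | alternative 3 | (E)-2-iodoethenyl derivative of ring B, bis-TES ether | I/C=C/[C@@H]1C(C)(C)[C@H](O[Si](CC)(CC)CC)CC[C@@]1(C)O[Si](CC)(CC)CC
A9 | alternative 3 | propyne | CC#C
A10 | alternative 3 | penta-silylated derivative of the target with free (S)-Cc hydroxyl | CC(=C/[C@H](O)[C@]12O[C@H]1[C@H](O[Si](C)(C)C(C)(C)C)C(CO[Si](C)(C)C(C)(C)C)=C[C@@H]2O[Si](C)(C)C(C)(C)C)/C=C/[C@@H]1C(C)(C)[C@H](O[Si](CC)(CC)CC)CC[C@@]1(C)O[Si](CC)(CC)CC
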